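**Compound numbers used throughout.** 1 2,2,6-trimethyl-4H-1,3-dioxin-4-one; 2 acetyl chloride; 3 keto-dioxinone; 4 (R)-3-hydroxytetradecanoic acid; 5 bis-silyl compound; 6 silyloxy acid; 7 acyl imidazole; 8 Weinreb amide; 9 diketo-dioxinone; 10 benzyl alcohol; 11 acylketene; 12 triketo ester; 13 cyclic aldol; 14 benzyl resorcylate; 15 its 4-O-benzyl ether; 16 the methyl ether of 15; 17 hydroxy ester; 18 acetate; 19 target. In the discussion the ring is counted C1 (carboxyl), C2 (methoxy), C4 (hydroxy), C6 (side chain); the systematic names count the ring the other way round.

## Analysis of the target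

Target 19 is a tetrasubstituted benzene: a benzoic acid with the carboxyl at C1, a methoxy group at C2, a free phenol at C4 and, at C6, a thirteen-carbon chain joined through a CH2 group and carrying an acetoxy group on its second carbon. That acetoxy carbon is the only stereocentre; it is (R) and sits between the benzylic CH2 and an unbranched undecyl chain. Nothing nearby can relay or correct its configuration, and with no second stereocentre a shortfall in enantiopurity could not be removed as a diastereomer. The sensitive groups are the secondary acetate (lost or shifted by base and nucleophiles), the free acid and the free phenol. The real hazard is the ortho relation between the C1 carboxyl and the oxygenated side chain: a free side-chain hydroxyl next to an ester or activated acid can close to the six-membered lactone (a 3,4-dihydroisocoumarin), after which the open acetoxy acid is not cleanly recoverable. The two ring oxygens must also be told apart (methyl at C2, hydrogen at C4), and the benzoate is flanked on both sides. The strategy rests on one reading of the structure: carboxyl at C1, oxygens at C2 and C4 and a carbon substituent at C6 form the pattern of a β-resorcylate, that is, of a linear 3,5,7-trioxo ester whose C2–C7 are folded into ring atoms C1–C6. Ring atom C6 with its side chain (C–CH2–CH(O)–C11H23) is then the intact fourteen-carbon skeleton of (R)-3-hydroxytetradecanoic acid 4, which has the right length and the right configuration.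

## Retrosynthetic reasoning

19 back to 18. The last bonds cut are the two benzyl C–O bonds, one on the carboxyl and one on the C4 oxygen. Both are cleaved by neutral hydrogenolysis in one operation, which leaves the acetate untouched and never creates a free side-chain hydroxyl beside a reactive carboxyl derivative. The forward step has to remove two benzyl groups and nothing else.

18 back to 16 (through 17). The acetate O–acyl bond is cut to reveal the alcohol 17, which is carried as its silyl ether in 16. An acetate could not survive the enolate chemistry that builds the chain (it would be enolized, attacked or eliminated), so the oxygen travels as a robust silyl ether and is exchanged late. The forward step must take the silyl group off without generating an alkoxide and must acylate 17 before it can lactonize.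

16 back to 15 and 14. The O–methyl bond at C2 and the O–benzyl bond at C4 are cut in that order. In 14 the C2 phenol is tied to the ester carbonyl by a hydrogen bond while the C4 phenol is free and more acidic, so the first alkylation goes to C4. That alkylation is chosen as a benzylation so that the group leaves with the benzyl ester at the end, and the second alkylation puts the methyl on C2.

14 back to 9 and 10 (through 13, 12 and 11). This is the central disconnection. The ring bond C1–C6 is opened in a retro-aldol sense and the two phenols are written as ketones, which unfolds the arene into the triketo ester 12 by way of the cyclic aldol 13. The ester C–O bond of 12 is then cut back to the acylketene 11 and benzyl alcohol 10, and 11 is stored as the dioxinone 9. Cutting here means that the whole substitution pattern of the ring follows from the connectivity of a chain, so no aromatic substitution has to be steered. The forward reaction has to release 11, trap it with 10, select the C2-to-C7 aldol among the possible cyclization modes and leave the silyloxy stereocentre, β to the C7 ketone, alone.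

9 back to 3 and 8. The bond between chain C6 and C7 is cut, a crossed Claisen disconnection between the terminal carbon of keto-dioxinone 3 and the acyl carbon of the Weinreb amide 8. This puts every atom near the stereocentre into a single acyl donor, so the stereocentre is bought rather than made. The forward step needs the dianion of 3 to add through its terminal carbon and needs the donor not to be enolized.

8 back to 6 and 4 (through 7 and 5). The amide and silyl ether are traced to the chiral-pool acid 4. The acyl imidazole 7 is used only in passing. As a direct donor it would bring one equivalent of acidic N–H heterocycle to the dianion, and its α-CH2, more acidic than that of an amide, lies β to the silyloxy group; the amide 8 is isolable, free of acidic N–H and a weaker carbon acid.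

3 back to 1 and 2. The bond between the exocyclic carbon of 1 and the acetyl carbon of 2 is cut, a vinylogous C-acylation that supplies chain C3–C6 from two inexpensive compounds.

## Alternatives that were turned down

Alternative 1: The ring bonds C1–C2 and C5–C6 are cut, giving a [4+2] benzannulation between the chiral ynoate benzyl (5R)-5-acetoxyhexadec-2-ynoate A2 and the electron-rich diene 1,1-dimethoxy-3-(trimethylsilyloxy)buta-1,3-diene A3. In the forward direction the nucleophilic terminus of A3 adds to the alkyl-bearing alkyne carbon of A2 and the ring closes. It then aromatizes by expelling one methoxy group and, after loss of the silyl group, gives benzyl 2-[(2R)-2-acetoxytridecyl]-4-hydroxy-6-methoxybenzoate A1, one hydrogenolysis from 19. This route is stronger than the chosen one on two points. The C2 methoxy and C4 hydroxy arrive already differentiated, so steps 6 and 7 would not be needed. The acetate is also in place before the ring exists, so the silyl-to-acetate exchange of step 8 and its lactonization hazard disappear. Against it, A2 is a β-alkyl ynoate with a single activating group and therefore a poor dienophile, whereas dienes such as A3 react cleanly only with doubly activated or terminal alkynes. At the temperatures such a partner needs, A3 is prone to silyl migration and hydrolysis, and a stepwise conjugate-addition pathway can stop at open-chain adducts or pyranones. The propargylic CH2 of A2 lies next to the acetoxy carbon, so isomerization to the allenoate followed by loss of acetate is a further drain. A2 also needs its own enantioselective preparation. The chosen route pays three extra functional-group steps, but it forms the ring by an intramolecular aldol whose regiochemistry is fixed by connectivity and which is driven by aromatization.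

Alternative 2: The C6–CH2 bond and the C1–carboxyl bond are cut together, as an aryne acyl-alkylation. Fluoride releases the aryne from 5-(benzyloxy)-3-methoxy-2-(trimethylsilyl)phenyl trifluoromethanesulfonate A5. The anion of dibenzyl malonate A6 adds at the aryne carbon remote from the methoxy group, the aryl anion closes onto an ester carbonyl, and the four-membered ring reopens to give the homophthalate benzyl 4-(benzyloxy)-2-[2-(benzyloxy)-2-oxoethyl]-6-methoxybenzoate A4. In its favour, the regiochemistry is reliably set by the 3-methoxy group of the aryne, and the two ring oxygens are differentiated from the start, which is better than the chosen route on that point. Against it, A4 contains only the ring and a two-carbon arm. The undecyl chain and the stereocentre are still missing, the two benzyl esters must be told apart, and the arm must be brought to the aldehyde level. The stereocentre would then be made by reagent control beside an ester that captures any alkoxide as the lactone. A5 itself takes several steps. The chosen route is much shorter overall, and its key step delivers the ring with the complete, enantiopure side chain attached.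

Alternative 3: The bond from the stereocentre to the undecyl chain and the acetate O–acyl bond are cut. The arylacetaldehyde benzyl 4-(benzyloxy)-2-methoxy-6-(2-oxoethyl)benzoate A8 and acetyl bromide A9 give the racemic bromo acetate benzyl 2-(2-acetoxy-2-bromoethyl)-4-(benzyloxy)-6-methoxybenzoate A10 in the flask. NiBr2·glyme A12 with a chiral bis(oxazoline) ligand then couples A10 enantioconvergently with undecylzinc bromide A11 to give benzyl 2-[(2R)-2-acetoxytridecyl]-4-(benzyloxy)-6-methoxybenzoate A7. A7 is the same compound as 18, so the two routes meet one step before the target. This route is stronger in that the stereocentre is created directly as the acetate: there is no hydroxyl protecting group and no free alcohol, so the hazard of step 8 does not exist, and the chain length is freely variable. Against it, A8 must first be built with all ring substituents in place, for example by way of A4. As an arylacetaldehyde ortho to an ester it enolizes easily and its enol can close onto the ester to an isocoumarin. A10 can lose HBr to a conjugated enol acetate. The sense and level of induction depend entirely on the catalyst, with a crowded Lewis-basic arene close to the radical centre, and any minor enantiomer would be carried into 19 with no diastereomer to separate. The chosen route instead takes the stereocentre at full purity from 4 and never breaks a bond to it, and it pays for this with protecting-group exchanges.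

Key step: step 5

Assumption: (R)-3-hydroxytetradecanoic acid 4 is taken as a purchasable enantiopure compound. No bond to its C3 is broken anywhere, and the CIP ranking (O > ring-side CH2 > undecyl > H) is unchanged, so (R) in 4 becomes (R) in 19.

## Route

Step 1
Reactants: 1 2,2,6-trimethyl-4H-1,3-dioxin-4-one; 2 acetyl chloride
Product: 3 2,2-dimethyl-6-(2-oxopropyl)-4H-1,3-dioxin-4-one
Conditions: 1 (2 equiv), LiN(SiMe3)2 (2 equiv), THF, −78 °C; then 2 (1 equiv), −78 → −20 °C; aq. NH4Cl
Reagents that add atoms: none
Why: Deprotonation of the 6-methyl group gives the lithium dienolate of 1, which undergoes vinylogous Claisen-type C-acylation by acetyl chloride at the exocyclic carbon. The second equivalent of enolate takes up the proton of the more acidic product and so protects it from a second acylation.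

Step 2
Reactants: 4 (R)-3-hydroxytetradecanoic acid
Product: 6 (3R)-3-(tert-butyldimethylsilyloxy)tetradecanoic acid, via bis-silyl compound 5 (not isolated)
Conditions: TBSCl (2.5 equiv), imidazole, DMF, rt; then K2CO3, MeOH/THF/H2O, rt; aq. citric acid to pH 4
Reagents that add atoms: tert-butyldimethylsilyl chloride, CC(C)(C)[Si](C)(C)Cl
Why: Imidazole-promoted silylation covers both the hydroxyl and the carboxyl, and the labile silyl ester of 5 is then cleaved selectively by mild carbonate solvolysis while the secondary silyl ether stays. The stereocentre takes no part.

Step 3
Reactants: 6 (3R)-3-(tert-butyldimethylsilyloxy)tetradecanoic acid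
Product: 8 (3R)-3-(tert-butyldimethylsilyloxy)-N-methoxy-N-methyltetradecanamide, via acyl imidazole 7 (not isolated)
Conditions: 1,1'-carbonyldiimidazole (1.2 equiv), CH2Cl2, rt; then MeNHOMe·HCl (1.5 equiv), rt
Reagents that add atoms: N,O-dimethylhydroxylamine hydrochloride, CNOC.Cl
Why: Carbonyldiimidazole activation gives acyl imidazole 7, and its aminolysis gives the Weinreb amide. No base strong enough to enolize the acyl group is present, so the β-silyloxy stereocentre is safe.

Step 4
Reactants: 3 2,2-dimethyl-6-(2-oxopropyl)-4H-1,3-dioxin-4-one; 8 (3R)-3-(tert-butyldimethylsilyloxy)-N-methoxy-N-methyltetradecanamide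
Product: 9 6-[(6R)-6-(tert-butyldimethylsilyloxy)-2,4-dioxoheptadecyl]-2,2-dimethyl-4H-1,3-dioxin-4-one
Conditions: 3 (2 equiv), LiN(iPr)2 (4.2 equiv), THF, −78 °C; then 8 (1 equiv), −78 → −40 °C; aq. NH4Cl
Reagents that add atoms: none
Why: Double deprotonation of 3 gives a dianion whose terminal, less stabilized carbanion adds to the amide (crossed Claisen acylation of a β-dicarbonyl dianion, Weinreb ketone synthesis). The chelated tetrahedral adduct keeps the new ketone masked until the quench, and 8 is a weaker carbon acid than the methyl ketone whose enolate attacks it, so enolization of 8 and loss of silanolate should not compete.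

Step 5
Reactants: 9 6-[(6R)-6-(tert-butyldimethylsilyloxy)-2,4-dioxoheptadecyl]-2,2-dimethyl-4H-1,3-dioxin-4-one; 10 benzyl alcohol
Product: 14 benzyl 2-[(2R)-2-(tert-butyldimethylsilyloxy)tridecyl]-4,6-dihydroxybenzoate, via acylketene 11 (not isolated), via triketo ester 12 (not isolated), via cyclic aldol 13 (not isolated)
Conditions: 10 (1.5 equiv), PhMe, 110 °C; cool; then Cs2CO3, iPrOH/CH2Cl2, rt; then AcOH to pH 5
Reagents that add atoms: none
Why: Heating 9 sets off a retro-[4+2] cycloreversion of the dioxinone that expels acetone and leaves acylketene 11, which benzyl alcohol 10 captures at the ketene carbon to give β-keto ester 12. Under Cs2CO3 the C2 methylene of 12, acidified by the ester and the C3 ketone, adds as its enolate to the C7 ketone; this intramolecular aldol forms the bond that becomes C1–C6 of the arene and gives cyclic aldol 13. E1cB loss of water and enolization of the two remaining ring ketones then give resorcylate 14, with aromatization as the driving force and the mildly acidic finish completing the dehydration. The closest known reaction type is dioxinone thermolysis with alcohol trapping followed by the biomimetic aldol aromatization of 3,5,7-triketo esters to β-resorcylates. The single six-membered carbocycle closes in the 6-(enolexo)-exo-trig mode. No stereocentre is created, since the two sp3 ring centres of 13 are erased on aromatization, and the C9 silyloxy stereocentre lies outside the reacting array. The step needs the C2-to-C7 aldol to win over Claisen closure of C6 onto the ester carbonyl, over pyranone formation by oxygen capture of 11, and over β-elimination of silanolate across C8–C9. A ketone is the better electrophile than a benzyl ester under weak base, excess 10 outruns internal oxygen capture, and the singly activated C8–H is far less acidic than the doubly activated C2, C4 and C6 methylenes, so carbonate should not form the enolate that elimination requires.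

Step 6
Reactants: 14 benzyl 2-[(2R)-2-(tert-butyldimethylsilyloxy)tridecyl]-4,6-dihydroxybenzoate
Product: 15 benzyl 4-(benzyloxy)-2-[(2R)-2-(tert-butyldimethylsilyloxy)tridecyl]-6-hydroxybenzoate
Conditions: BnBr (1.05 equiv), K2CO3, acetone, rt
Reagents that add atoms: benzyl bromide, BrCc1ccccc1
Why: Williamson etherification. The phenol para to the ester is free and the more acidic one, while the ortho phenol is held in a hydrogen bond to the ester carbonyl, so one equivalent of benzyl bromide should alkylate only the para oxygen.

Step 7
Reactants: 15 benzyl 4-(benzyloxy)-2-[(2R)-2-(tert-butyldimethylsilyloxy)tridecyl]-6-hydroxybenzoate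
Product: 16 benzyl 4-(benzyloxy)-2-[(2R)-2-(tert-butyldimethylsilyloxy)tridecyl]-6-methoxybenzoate
Conditions: MeI (3 equiv), K2CO3, DMF, 40 °C
Reagents that add atoms: iodomethane, CI
Why: Williamson methylation of the remaining, chelated phenol under more forcing conditions (polar solvent, excess iodomethane). The silyl ether and both benzyl groups are inert to carbonate.

Step 8
Reactants: 16 benzyl 4-(benzyloxy)-2-[(2R)-2-(tert-butyldimethylsilyloxy)tridecyl]-6-methoxybenzoate
Product: 18 benzyl 2-[(2R)-2-acetoxytridecyl]-4-(benzyloxy)-6-methoxybenzoate, via hydroxy ester 17 (not isolated)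
Conditions: HF·pyridine, pyridine, THF, 0 °C → rt; cold aq. NaHCO3 work-up; crude 17, Ac2O, pyridine, DMAP (cat.), CH2Cl2, 0 °C
Reagents that add atoms: acetic anhydride, CC(=O)OC(C)=O
Why: Buffered fluoride desilylation frees the alcohol without ever forming an alkoxide, and DMAP-catalysed acetylation of the unhindered secondary alcohol is expected to outrun its attack on the doubly ortho-substituted benzoate. Acylation occurs at oxygen, so the C–O bond and the (R) configuration are retained.

Step 9
Reactants: 18 benzyl 2-[(2R)-2-acetoxytridecyl]-4-(benzyloxy)-6-methoxybenzoate
Product: 19 2-[(2R)-2-acetoxytridecyl]-4-hydroxy-6-methoxybenzoic acid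
Conditions: H2 (1 atm), Pd/C (10 wt% Pd), EtOAc, rt
Reagents that add atoms: none
Why: Catalytic hydrogenolysis cleaves the benzyl ester and the benzyl aryl ether together under neutral conditions. The homobenzylic acetate, the aryl methyl ether and the arene are not reduced.

## Compound list

1 | 2,2,6-trimethyl-4H-1,3-dioxin-4-one | CC1=CC(=O)OC(C)(C)O1 | starting material
2 | acetyl chloride | CC(=O)Cl | starting material
3 | 2,2-dimethyl-6-(2-oxopropyl)-4H-1,3-dioxin-4-one | CC(=O)CC1=CC(=O)OC(C)(C)O1 | intermediate
4 | (R)-3-hydroxytetradecanoic acid | CCCCCCCCCCC[C@H](CC(=O)O)O | starting material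
5 | tert-butyldimethylsilyl (3R)-3-(tert-butyldimethylsilyloxy)tetradecanoate | CCCCCCCCCCC[C@H](CC(=O)O[Si](C)(C)C(C)(C)C)O[Si](C)(C)C(C)(C)C | intermediate
6 | (3R)-3-(tert-butyldimethylsilyloxy)tetradecanoic acid | CCCCCCCCCCC[C@H](CC(=O)O)O[Si](C)(C)C(C)(C)C | intermediate
7 | (3R)-3-(tert-butyldimethylsilyloxy)-1-(1H-imidazol-1-yl)tetradecan-1-one | CCCCCCCCCCC[C@H](CC(=O)n1ccnc1)O[Si](C)(C)C(C)(C)C | intermediate
8 | (3R)-3-(tert-butyldimethylsilyloxy)-N-methoxy-N-methyltetradecanamide | CCCCCCCCCCC[C@H](CC(=O)N(C)OC)O[Si](C)(C)C(C)(C)C | intermediate
9 | 6-[(6R)-6-(tert-butyldimethylsilyloxy)-2,4-dioxoheptadecyl]-2,2-dimethyl-4H-1,3-dioxin-4-one | CCCCCCCCCCC[C@H](CC(=O)CC(=O)CC1=CC(=O)OC(C)(C)O1)O[Si](C)(C)C(C)(C)C | intermediate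
10 | benzyl alcohol | OCc1ccccc1 | starting material
11 | (9R)-9-(tert-butyldimethylsilyloxy)icos-1-ene-1,3,5,7-tetrone (acylketene) | CCCCCCCCCCC[C@H](CC(=O)CC(=O)CC(=O)C=C=O)O[Si](C)(C)C(C)(C)C | intermediate
12 | benzyl (9R)-9-(tert-butyldimethylsilyloxy)-3,5,7-trioxoicosanoate | CCCCCCCCCCC[C@H](CC(=O)CC(=O)CC(=O)CC(=O)OCc1ccccc1)O[Si](C)(C)C(C)(C)C | intermediate
13 | benzyl 2-[(2R)-2-(tert-butyldimethylsilyloxy)tridecyl]-2-hydroxy-4,6-dioxocyclohexane-1-carboxylate (mixture at the two transient ring centres) | CCCCCCCCCCC[C@H](CC1(O)CC(=O)CC(=O)C1C(=O)OCc1ccccc1)O[Si](C)(C)C(C)(C)C | intermediate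
14 | benzyl 2-[(2R)-2-(tert-butyldimethylsilyloxy)tridecyl]-4,6-dihydroxybenzoate | CCCCCCCCCCC[C@H](Cc1cc(O)cc(O)c1C(=O)OCc1ccccc1)O[Si](C)(C)C(C)(C)C | intermediate
15 | benzyl 4-(benzyloxy)-2-[(2R)-2-(tert-butyldimethylsilyloxy)tridecyl]-6-hydroxybenzoate | CCCCCCCCCCC[C@H](Cc1cc(OCc2ccccc2)cc(O)c1C(=O)OCc1ccccc1)O[Si](C)(C)C(C)(C)C | intermediate
16 | benzyl 4-(benzyloxy)-2-[(2R)-2-(tert-butyldimethylsilyloxy)tridecyl]-6-methoxybenzoate | CCCCCCCCCCC[C@H](Cc1cc(OCc2ccccc2)cc(OC)c1C(=O)OCc1ccccc1)O[Si](C)(C)C(C)(C)C | intermediate
17 | benzyl 4-(benzyloxy)-2-[(2R)-2-hydroxytridecyl]-6-methoxybenzoate | CCCCCCCCCCC[C@H](Cc1cc(OCc2ccccc2)cc(OC)c1C(=O)OCc1ccccc1)O | intermediate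
18 | benzyl 2-[(2R)-2-acetoxytridecyl]-4-(benzyloxy)-6-methoxybenzoate | CCCCCCCCCCC[C@H](Cc1cc(OCc2ccccc2)cc(OC)c1C(=O)OCc1ccccc1)OC(C)=O | intermediate
19 | 2-[(2R)-2-acetoxytridecyl]-4-hydroxy-6-methoxybenzoic acid | CCCCCCCCCCC[C@H](Cc1cc(O)cc(OC)c1C(=O)O)OC(C)=O | target

## Step count and risk

Total: 9 steps. Longest linear sequence: 8 steps (4 through steps 2, 3, 4, 5, 6, 7, 8 and 9 to 19); the branch from 1 joins at step 4.

Step 5 (key step). The most likely failure is capture of the acylketene by an enol oxygen of its own diketone, giving pyranone formation instead of the benzyl ester. Behind that come closure of the triketo ester through oxygen or through the Claisen mode, and base-induced loss of silanolate across C8–C9 before the ring is aromatic. Fallback: aromatize before the dioxinone is opened, so that no free acylketene is ever formed. The fallback sets out from 9, which is treated with Et3N in CH2Cl2 at room temperature. The nucleophilic ring carbon of the dioxinone then adds to the far ketone, and dehydration should give the acetonide-protected resorcylate 7-hydroxy-2,2-dimethyl-5-[(2R)-2-(tert-butyldimethylsilyloxy)tridecyl]-4H-1,3-benzodioxin-4-one F1. Its only free phenol is benzylated (BnBr, K2CO3, acetone) to 7-(benzyloxy)-2,2-dimethyl-5-[(2R)-2-(tert-butyldimethylsilyloxy)tridecyl]-4H-1,3-benzodioxin-4-one F2. Opening of F2 with NaOCH2Ph (from NaH and 10 in THF) expels acetone and comes back to the route at 15, which also makes step 6 unnecessary.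

Step 4. The most likely failure is proton transfer from the α-CH2 of 8 to the strongly basic dianion in place of addition, followed by expulsion of silanolate, or simply incomplete acylation of a hindered, aggregated dianion. Fallback: soft enolization in place of a preformed dianion, setting out from 6 and 1. Acid 6 is converted with 1-chloro-N,N,2-trimethylprop-1-en-1-amine (CH2Cl2, 0 °C, neutral) into (3R)-3-(tert-butyldimethylsilyloxy)tetradecanoyl chloride F3. The dienolate of 1 is acylated with allyl 3-chloro-3-oxopropanoate to give allyl 4-(2,2-dimethyl-4-oxo-4H-1,3-dioxin-6-yl)-3-oxobutanoate F4. F4 is C-acylated by F3 under MgCl2 and pyridine in CH2Cl2 at 0 °C to give allyl (5R)-5-(tert-butyldimethylsilyloxy)-2-[2-(2,2-dimethyl-4-oxo-4H-1,3-dioxin-6-yl)acetyl]-3-oxohexadecanoate F5. Deallylation and decarboxylation of F5 with catalytic Pd(PPh3)4 and morpholine in THF comes back to the route at 9.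

Step 8. The most likely failure is lactonization of the freed alcohol onto the neighbouring benzyl ester, with loss of benzyl alcohol, during desilylation, work-up or concentration before the acetylation can take place. Fallback: a direct silyl-to-acetyl exchange that never passes through the free alcohol. It sets out from 16, which is treated with Ac2O and catalytic Cu(OTf)2 in CH2Cl2 at 0 °C, so that the silyl ether oxygen is acylated and the silyl group leaves as its acetate. It comes back to the route at 18 and makes no new compound (F0).

Step 6. The most likely failure is incomplete discrimination between the two phenols, that is, partial alkylation of the chelated oxygen or unreacted diol, giving a mixture that is tedious to separate. Fallback: Mitsunobu etherification, which responds to acidity and accessibility and not to phenoxide concentration. It sets out from 14, which is treated with 10, PPh3 and diisopropyl azodicarboxylate in THF at 0 °C. Only the free, more acidic para phenol should react, and the fallback comes back to the route at 15 without any new compound (F0).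

## Further compounds

F1 | step 5 | 7-hydroxy-2,2-dimethyl-5-[(2R)-2-(tert-butyldimethylsilyloxy)tridecyl]-4H-1,3-benzodioxin-4-one | CCCCCCCCCCC[C@H](Cc1cc(O)cc2OC(C)(C)OC(=O)c12)O[Si](C)(C)C(C)(C)C
F2 | step 5 | 7-(benzyloxy)-2,2-dimethyl-5-[(2R)-2-(tert-butyldimethylsilyloxy)tridecyl]-4H-1,3-benzodioxin-4-one | CCCCCCCCCCC[C@H](Cc1cc(OCc2ccccc2)cc2OC(C)(C)OC(=O)c12)O[Si](C)(C)C(C)(C)C
F3 | step 4 | (3R)-3-(tert-butyldimethylsilyloxy)tetradecanoyl chloride | CCCCCCCCCCC[C@H](CC(Cl)=O)O[Si](C)(C)C(C)(C)C
F4 | step 4 | allyl 4-(2,2-dimethyl-4-oxo-4H-1,3-dioxin-6-yl)-3-oxobutanoate | C=CCOC(=O)CC(=O)CC1=CC(=O)OC(C)(C)O1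
F5 | step 4 | allyl (5R)-5-(tert-butyldimethylsilyloxy)-2-[2-(2,2-dimethyl-4-oxo-4H-1,3-dioxin-6-yl)acetyl]-3-oxohexadecanoate | CCCCCCCCCCC[C@H](CC(=O)C(C(=O)OCC=C)C(=O)CC1=CC(=O)OC(C)(C)O1)O[Si](C)(C)C(C)(C)C
F0 | step 8 | none | none
F0 | step 6 | none | none
A1 | alternative 1 | benzyl 2-[(2R)-2-acetoxytridecyl]-4-hydroxy-6-methoxybenzoate | CCCCCCCCCCC[C@H](Cc1cc(O)cc(OC)c1C(=O)OCc1ccccc1)OC(C)=O
A2 | alternative 1 | benzyl (5R)-5-acetoxyhexadec-2-ynoate | CCCCCCCCCCC[C@H](CC#CC(=O)OCc1ccccc1)OC(C)=O
A3 | alternative 1 | 1,1-dimethoxy-3-(trimethylsilyloxy)buta-1,3-diene | COC(OC)=CC(=C)O[Si](C)(C)C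
A4 | alternative 2 | benzyl 4-(benzyloxy)-2-[2-(benzyloxy)-2-oxoethyl]-6-methoxybenzoate | COc1cc(OCc2ccccc2)cc(CC(=O)OCc2ccccc2)c1C(=O)OCc1ccccc1
A5 | alternative 2 | 5-(benzyloxy)-3-methoxy-2-(trimethylsilyl)phenyl trifluoromethanesulfonate | COc1cc(OCc2ccccc2)cc(OS(=O)(=O)C(F)(F)F)c1[Si](C)(C)C
A6 | alternative 2 | dibenzyl malonate | O=C(CC(=O)OCc1ccccc1)OCc1ccccc1
A7 | alternative 3 | benzyl 2-[(2R)-2-acetoxytridecyl]-4-(benzyloxy)-6-methoxybenzoate | CCCCCCCCCCC[C@H](Cc1cc(OCc2ccccc2)cc(OC)c1C(=O)OCc1ccccc1)OC(C)=O
A8 | alternative 3 | benzyl 4-(benzyloxy)-2-methoxy-6-(2-oxoethyl)benzoate | COc1cc(OCc2ccccc2)cc(CC=O)c1C(=O)OCc1ccccc1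
A9 | alternative 3 | acetyl bromide | CC(=O)Br
A10 | alternative 3 | benzyl 2-(2-acetoxy-2-bromoethyl)-4-(benzyloxy)-6-methoxybenzoate (racemic) | COc1cc(OCc2ccccc2)cc(CC(Br)OC(C)=O)c1C(=O)OCc1ccccc1
A11 | alternative 3 | undecylzinc bromide | CCCCCCCCCCC[Zn]Br
A12 | alternative 3 | nickel dibromide 1,2-dimethoxyethane complex | COCCOC.Br[Ni]Br
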